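The cycloheptene is cut between a three-carbon unit, C10–C1–C5 (the two methyl-bearing ring carbons and the side-chain carbon between them, a pentan-3-one pattern), and a four-carbon unit, C6–C9 (alkene CH, both lactone-fusion carbons, ring CH2, a furan pattern). A [4+3] cycloaddition of the 1,3-dimethyl-2-oxyallyl cation to furan forms C5–C6 and C9–C10 at once and gives a meso 8-oxabicyclo[3.2.1]octenone. Its oxygen bridge, absent from the target, is then spent twice: C6–O leaves in a desymmetrising β-elimination that creates C5=C6, and C9–O relays its configuration to C7 by Claisen rearrangement. The C1 ketone becomes the side-chain carbon by allylboration.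

Key step: step 1

Numbering used throughout: C1 = ring CH carrying the side chain C2(O)–C3–C4(O); C5 = ring C(CH3)=; C6 = ring =CH; C7, C8 = lactone fusion (C7–C11, C8–O); C9 = ring CH2; C10 = ring CH(CH3); C11, C12, C13 = lactone α-carbon, carbonyl, exocyclic CH2. β is the face of the seven-membered ring that carries the C10 methyl, α the other face.

Assumption: the (R,R) lithium amide is taken to remove the α-proton on the side that becomes C5; if the sense is found to be opposite, the (S,S) amide is used with no other change.

Step 1
Reactants: 1 (furan), 2 (2,4-dibromopentan-3-one)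
Product: 4 meso-2,4-dimethyl-8-oxabicyclo[3.2.1]oct-6-en-3-one (diequatorial methyls), via oxyallyl cation 3 (not isolated)
Conditions: NaI, Cu powder, furan (excess), MeCN, rt
Reagents that add atoms: none
Why: Reductive removal of both bromides (NaI, copper metal) gives the 1,3-dimethyl-2-oxyallyl cation 3, a two-π-electron three-carbon unit (C10–C1–C5) that adds across C2 and C5 of furan in a [4+3] cycloaddition (oxyallyl cation–furan cycloaddition), forming the C5–C6 and C9–C10 σ bonds in one operation. The seven-membered carbocycle is closed by intermolecular cycloaddition (both ends of the allyl cation bond to the diene termini, concerted or in rapid succession), and the furan oxygen becomes a one-atom bridge, so the same event closes a tetrahydropyranone and a 2,5-dihydrofuran ring. Of the four new stereocentres, C6 and C9 follow from suprafacial addition to furan, and C5 and C10 from the W geometry of the cation (methyls cis to each other) together with the compact, boat-like transition state (both methyls equatorial, anti to the oxygen bridge). The product is meso, so only relative control is needed. The step needs periselectivity over Friedel–Crafts-type alkylation of furan and diastereoselectivity for the diequatorial isomer; the weakly Lewis-acidic reductive conditions with excess furan should secure the first, the W cation and compact approach the second, and minor α-epimers should converge on 4 on base equilibration.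

Step 2
Reactants: 4 (meso ketone)
Product: 6 triethylsilyl enol ether (C1–C5 enol ether of the bicycle), via lithium enolate 5 (not isolated)
Conditions: (R,R)-bis(1-phenylethyl)amine, n-BuLi, Et3SiCl (in situ), THF, −100 °C
Reagents that add atoms: chlorotriethylsilane, CC[Si](Cl)(CC)CC
Why: Enantiotopic-proton-selective deprotonation of the meso ketone by the C2-symmetric chiral lithium amide under in situ silyl chloride trapping (desymmetrising enolisation; the axial α-hydrogens are aligned with the carbonyl π system) removes the mirror plane, so that C6, C9 and C10 become defined without any new stereocentre being formed.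

Step 3
Reactants: 6 (silyl enol ether)
Product: 7 2,7-dimethyl-6-(triethylsilyloxy)cyclohepta-2,4-dien-1-one (9α-silyloxy; 10β-methyl)
Conditions: Et3SiOTf (10 mol %), CH2Cl2, −78 °C to −40 °C; Et3N quench
Reagents that add atoms: none
Why: The silyl triflate silylates the bridging oxygen and the silyl enol ether then expels the C6–O bond (vinylogous E1cB-type β-elimination, the silyl-triflate-induced opening of 8-oxabicyclo[3.2.1]oct-6-en-3-ones), which forms the C5=C6 enone, leaves the silyl group on O9 and regenerates the catalyst by silyl transfer from the carbonyl oxygen; C9 and C10 are not touched, and low temperature with amine quench should keep the β-silyloxy ketone from eliminating further.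

Step 4
Reactants: 7 (dienone)
Product: 8 1β-hydroxy dienol silyl ether
Conditions: (S)-Me-CBS oxazaborolidine (0.2 equiv), catecholborane, toluene, −78 °C; aq. NaOH work-up
Reagents that add atoms: none
Why: Corey–Bakshi–Shibata 1,2-reduction of the dienone: with the alkenyl branch as the large group the (S)-catalyst delivers hydride to the α face of C1, which is also the face anti to the adjacent C10 methyl, and so sets the 1β-alcohol.

Step 5
Reactants: 8 (dienol)
Product: 10 1β-(methoxycarbonyloxy)-9α-hydroxy diene, via methyl carbonate 9 (not isolated)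
Conditions: ClCO2Me, pyridine, DMAP (cat.), CH2Cl2, 0 °C; then HF·pyridine, THF, 0 °C to rt
Reagents that add atoms: methyl chloroformate, COC(=O)Cl
Why: Acylation of the only free hydroxyl followed by fluoride cleavage of the silyl ether in the same flask; the methyl carbonate is the leaving group for step 7 and, being trans to O9, cannot migrate, and no stereocentre is affected.

Step 6
Reactants: 10 (hydroxy carbonate)
Product: 12 7α-(dimethylcarbamoylmethyl) carbonate with C5=C6 and C8=C9, via ketene N,O-acetal 11 (not isolated)
Conditions: MeC(OMe)2NMe2, toluene, 110 °C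
Reagents that add atoms: N,N-dimethylacetamide dimethyl acetal, COC(C)(OC)N(C)C
Why: Eschenmoser–Claisen rearrangement: exchange with the amide acetal gives the C9 ketene N,O-acetal, whose suprafacial [3,3] shift across C9–C8=C7 trades the α C9–O bond for an α C7–C11 bond (1,3-chirality transfer within the ring) and moves the alkene to C8=C9, while the C1 carbonate lacks the vinyl ether and stays.

Step 7
Reactants: 12 (amide carbonate)
Product: 13 6α-pinacolboryl allylboronate with C1=C5
Conditions: CuCl (5 mol %), Xantphos (5 mol %), KOt-Bu (10 mol %), B2pin2, THF, rt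
Reagents that add atoms: bis(pinacolato)diboron, CC1(C)OB(OC1(C)C)B1OC(C)(C)C(C)(C)O1
Why: Copper-catalysed γ-selective allylic borylation of the carbonate (formal anti-SN2' substitution by a boryl copper species: syn borylcupration of C5=C6 on the α face, then anti β-elimination of the β carbonate) puts boron on C6 on the α face and moves the alkene to C1=C5.

Step 8
Reactants: 13 (allylboronate), 14 (3-(tert-butyldimethylsilyloxy)propanal)
Product: 15 hydroxy amide with the complete side chain (1α side chain; 2S carbinol)
Conditions: toluene, 80 °C; aq. NaHCO3 work-up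
Reagents that add atoms: none
Why: Allylboration through a closed, chair-like six-membered transition state (Zimmerman–Traxler type): the boron-bound aldehyde bonds to C1 on the boron-bearing α face, which sets C1 and restores C5=C6, and because the ring fixes C10 cis to C6 (a Z-type γ-substituent, axial in the chair, aldehyde chain equatorial) the syn carbinol, here (2S), is expected.

Step 9
Reactants: 15 (hydroxy amide)
Product: 17 9β-iodo cis-lactone, via iminium ether iodide 16 (not isolated)
Conditions: I2, THF/H2O, 0 °C to rt; aq. NaHCO3/Na2S2O3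
Reagents that add atoms: iodine, [I][I]; water, O
Why: Iodolactonisation of the γ,δ-unsaturated amide: the amide oxygen on the α side chain closes 5-exo onto the C8=C9 iodonium ion (anti addition, hence cis-fused lactone with 8α oxygen and 9β iodine) and the iminium ether is hydrolysed by water, whereas closure onto C5=C6 would require anti-Markovnikov attack at C6 and a congested tertiary iodide.

Step 10
Reactants: 17 (iodolactone)
Product: 18 cis-fused γ-lactone (C9 = CH2)
Conditions: Bu3SnH, AIBN (cat.), benzene, 80 °C
Reagents that add atoms: none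
Why: Radical chain dehalogenation with tin hydride turns the secondary iodide into the C9 methylene group without touching a stereocentre.

Step 11
Reactants: 18 (lactone)
Product: 21 α-methylene lactone (free 2-OH; 4-OTBS), via Mannich base 19 (not isolated), via ammonium iodide 20 (not isolated)
Conditions: LiN(SiMe3)2 (2.2 equiv), THF, −78 °C; [Me2N=CH2]I, −78 °C to rt; then MeI, MeOH, rt; then aq. NaHCO3, CH2Cl2, rt
Reagents that add atoms: Eschenmoser's salt, C=[N+](C)C.[I-]
Why: Standard α-methylenation of a γ-lactone: Mannich reaction of the lithium enolate with Eschenmoser's salt, quaternisation of the amine and mild-base elimination; the extra equivalent of base covers the free C2 hydroxyl and no ring stereocentre is affected.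

Step 12
Reactants: 21 (silyl ether)
Product: 22 2,4-diol
Conditions: HF·pyridine, pyridine, THF, 0 °C to rt
Reagents that add atoms: none
Why: Fluoride cleavage of the primary silyl ether under buffered, non-basic conditions that leave the α-methylene lactone alone.

Step 13
Reactants: 22 (diol)
Product: 23 4-O-acetate
Conditions: AcCl, 2,4,6-collidine, CH2Cl2, −78 °C
Reagents that add atoms: acetyl chloride, CC(=O)Cl
Why: Chemoselective acetylation of the primary hydroxyl at low temperature; the secondary C2 hydroxyl next to the branched C1 should react much more slowly.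

Step 14
Reactants: 23 (monoacetate), 24 (angelic acid)
Product: 25 target CNP0163960.1
Conditions: 2,4,6-trichlorobenzoyl chloride, Et3N, toluene, rt; then 23, DMAP, 60 °C
Reagents that add atoms: none
Why: Yamaguchi esterification through the mixed anhydride of angelic acid, the usual way to acylate a hindered secondary alcohol with this acid while keeping the Z alkene; the acetate already sits on the preferred primary position, so acyl migration is not expected.

Compound list
1 | furan | c1ccoc1 | starting material
2 | 2,4-dibromopentan-3-one (diastereomer mixture) | CC(Br)C(=O)C(C)Br | starting material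
3 | 1,3-dimethyl-2-oxyallyl cation, W-shaped zwitterion (not isolated) | C/C=C(\[O-])[CH+]C | intermediate
4 | meso-2,4-dimethyl-8-oxabicyclo[3.2.1]oct-6-en-3-one, both methyls equatorial (β), oxygen bridge α | O=C1[C@@H](C)[C@H]2C=C[C@H](O2)[C@H]1C | intermediate
5 | lithium C1–C5 enolate of 4 (not isolated) | C[C@H]1C([O-])=C(C)[C@H]2C=C[C@@H]1O2.[Li+] | intermediate
6 | 2,4-dimethyl-3-(triethylsilyloxy)-8-oxabicyclo[3.2.1]octa-2,6-diene (10β-methyl, α oxygen bridge) | C[C@H]1C(O[Si](CC)(CC)CC)=C(C)[C@H]2C=C[C@@H]1O2 | intermediate
7 | 2,7-dimethyl-6-(triethylsilyloxy)cyclohepta-2,4-dien-1-one, silyloxy (9α) and methyl (10β) trans | C[C@H]1C(=O)C(C)=CC=C[C@@H]1O[Si](CC)(CC)CC | intermediate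
8 | 2,7-dimethyl-6-(triethylsilyloxy)cyclohepta-2,4-dien-1-ol, 1β-OH (cis to the C10 methyl, trans to O9) | C[C@H]1[C@@H](O)C(C)=CC=C[C@@H]1O[Si](CC)(CC)CC | intermediate
9 | 1β-methyl carbonate of 8 (not isolated) | C[C@H]1[C@@H](OC(=O)OC)C(C)=CC=C[C@@H]1O[Si](CC)(CC)CC | intermediate
10 | 1β-(methoxycarbonyloxy)-9α-hydroxy-5,10β-dimethylcyclohepta-5,7-diene | C[C@H]1[C@@H](OC(=O)OC)C(C)=CC=C[C@@H]1O | intermediate
11 | C9 O-(1-dimethylaminovinyl) ketene N,O-acetal of 10 (not isolated) | C[C@H]1[C@@H](OC(=O)OC)C(C)=CC=C[C@@H]1OC(=C)N(C)C | intermediate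
12 | N,N-dimethyl-2-[1β-(methoxycarbonyloxy)-5,10β-dimethylcyclohepta-5,8-dien-7α-yl]acetamide | C[C@H]1[C@@H](OC(=O)OC)C(C)=C[C@H](CC(=O)N(C)C)C=C1 | intermediate
13 | N,N-dimethyl-2-[6α-(pinacolboryl)-5,10β-dimethylcyclohepta-1(5),8-dien-7α-yl]acetamide | C[C@H]1C=C(C)[C@H](B2OC(C)(C)C(C)(C)O2)[C@H](CC(=O)N(C)C)C=C1 | intermediate
14 | 3-(tert-butyldimethylsilyloxy)propanal | O=CCCO[Si](C)(C)C(C)(C)C | starting material
15 | N,N-dimethyl-2-{1α-[(1S)-1-hydroxy-3-(tert-butyldimethylsilyloxy)propyl]-5,10β-dimethylcyclohepta-5,8-dien-7α-yl}acetamide | C[C@H]1[C@H]([C@H](CCO[Si](C)(C)C(C)(C)C)O)C(C)=C[C@H](CC(=O)N(C)C)C=C1 | intermediate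
16 | 9β-iodo cyclic iminium ether iodide (not isolated) | C1C(=[N+](C)C)O[C@@H]2[C@@H](I)[C@@H](C)[C@H]([C@H](CCO[Si](C)(C)C(C)(C)C)O)C(C)=C[C@H]12.[I-] | intermediate
17 | 9β-iodo cis-fused γ-lactone (8α-O, 7α-C11) | C1C(=O)O[C@@H]2[C@@H](I)[C@@H](C)[C@H]([C@H](CCO[Si](C)(C)C(C)(C)C)O)C(C)=C[C@H]12 | intermediate
18 | cis-fused γ-lactone with C9 = CH2, free 2-OH, 4-OTBS | C1C(=O)O[C@@H]2C[C@@H](C)[C@H]([C@H](CCO[Si](C)(C)C(C)(C)C)O)C(C)=C[C@H]12 | intermediate
19 | α-(dimethylaminomethyl) lactone, C11 epimers (not isolated) | CN(C)CC1C(=O)O[C@@H]2C[C@@H](C)[C@H]([C@H](CCO[Si](C)(C)C(C)(C)C)O)C(C)=C[C@H]12 | intermediate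
20 | α-(trimethylammoniomethyl) lactone iodide (not isolated) | C[N+](C)(C)CC1C(=O)O[C@@H]2C[C@@H](C)[C@H]([C@H](CCO[Si](C)(C)C(C)(C)C)O)C(C)=C[C@H]12.[I-] | intermediate
21 | α-methylene lactone with free 2-OH and 4-OTBS | C=C1C(=O)O[C@@H]2C[C@@H](C)[C@H]([C@H](CCO[Si](C)(C)C(C)(C)C)O)C(C)=C[C@H]12 | intermediate
22 | α-methylene lactone 2,4-diol | C=C1C(=O)O[C@@H]2C[C@@H](C)[C@H]([C@H](CCO)O)C(C)=C[C@H]12 | intermediate
23 | α-methylene lactone 4-O-acetate with free 2-OH | C=C1C(=O)O[C@@H]2C[C@@H](C)[C@H]([C@H](CCOC(C)=O)O)C(C)=C[C@H]12 | intermediate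
24 | angelic acid, (Z)-2-methylbut-2-enoic acid | C/C=C(/C)C(=O)O | starting material
25 | CNP0163960.1, (3aR,6S,7R,8aR)-6-[(1S)-3-acetoxy-1-(angeloyloxy)propyl]-5,7-dimethyl-3-methylidene-3,3a,6,7,8,8a-hexahydro-2H-cyclohepta[b]furan-2-one | C=C1C(=O)O[C@@H]2C[C@@H](C)[C@H]([C@H](CCOC(C)=O)OC(=O)/C(C)=C\C)C(C)=C[C@H]12 | target

Total step count: 14. Longest linear sequence: 14 steps (from 1 and 2 to 25; 14 and 24 are bought).

Steps most likely to fail

Step 7 (with its follow-up in step 8). The borylcupration of the trisubstituted C5=C6 alkene may be slow on the α face next to the C7 side chain, the anti course of the substitution may erode, or the hindered allylboronate may transfer sluggishly. The fallback sets out from 8 and comes back at 15. Phenyl isocyanate converts 8 into the 1β-N-phenylcarbamate F1; HF·pyridine frees the C9 hydroxyl to give the hydroxy carbamate F2, and the Eschenmoser–Claisen rearrangement of step 6 gives the amide carbamate F3. Deprotonation of the carbamate N–H (n-BuLi), CuI and PhMe2SiLi then deliver silicon to C6 by carbamate-directed syn-SN2' displacement on the β face, giving the 6β-allylsilane F4. A TiCl4-mediated Hosomi–Sakurai reaction with 14 (anti-SE2', open transition state, syn product) forms the C1–C2 bond on the α face and gives 15.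

Step 9. The two alkenes may compete for the iodonium ion, with closure onto C6 instead of C8. The fallback sets out from 15 and comes back at 18. An amide-directed hydroboration ([Rh(nbd)2]BF4, triphenyl phosphite, pinacolborane, THF, 40 °C) should add boron to C8 syn to the chelating amide; catalytic hydroboration leaves the trisubstituted alkene alone. This gives the 8α-boronate F5 (the C2 hydroxyl is O-borylated in the flask). Oxidation (NaBO3·4H2O, THF/H2O) gives the 8α-hydroxy amide F6, and camphorsulfonic acid in toluene at 80 °C closes the cis lactone 18 with loss of dimethylamine, so step 10 is not needed.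

Step 4. Hydride delivery by the oxazaborolidine may show poor facial selectivity on this dienone, whose α' carbon is branched. The fallback sets out from 7 and comes back at 8. HF·pyridine at −20 °C gives the β-hydroxy dienone F7; its free C9 hydroxyl directs intramolecular hydride delivery (Me4NBH(OAc)3, MeCN/AcOH, −30 °C, Evans–Saksena anti reduction) to the α face of C1 and gives the trans-1,3-diol F8. The less hindered C9 hydroxyl is then silylated selectively (Et3SiCl, 2,6-lutidine, CH2Cl2, −78 °C) to return to 8.

Further compounds
F1 | step 7 | 1β-(N-phenylcarbamoyloxy) analogue of 8 (9α-OSiEt3) | C[C@H]1[C@@H](OC(=O)Nc2ccccc2)C(C)=CC=C[C@@H]1O[Si](CC)(CC)CC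
F2 | step 7 | 1β-(N-phenylcarbamoyloxy)-9α-hydroxy diene | C[C@H]1[C@@H](OC(=O)Nc2ccccc2)C(C)=CC=C[C@@H]1O
F3 | step 7 | 7α-(dimethylcarbamoylmethyl) 1β-N-phenylcarbamate with C5=C6 and C8=C9 | C[C@H]1[C@@H](OC(=O)Nc2ccccc2)C(C)=C[C@H](CC(=O)N(C)C)C=C1
F4 | step 7 | 6β-(dimethylphenylsilyl) allylsilane amide with C1=C5 | C[C@H]1C=C(C)[C@@H]([Si](C)(C)c2ccccc2)[C@H](CC(=O)N(C)C)C=C1
F5 | step 9 | 8α-pinacolboryl amide with O-pinacolboryl C2 hydroxyl | C[C@H]1[C@H]([C@H](CCO[Si](C)(C)C(C)(C)C)OB2OC(C)(C)C(C)(C)O2)C(C)=C[C@H](CC(=O)N(C)C)[C@H](B3OC(C)(C)C(C)(C)O3)C1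
F6 | step 9 | 8α-hydroxy amide | C[C@H]1[C@H]([C@H](CCO[Si](C)(C)C(C)(C)C)O)C(C)=C[C@H](CC(=O)N(C)C)[C@H](O)C1
F7 | step 4 | 6-hydroxy-2,7-dimethylcyclohepta-2,4-dien-1-one (9α-OH, 10β-methyl) | C[C@H]1C(=O)C(C)=CC=C[C@@H]1O
F8 | step 4 | 2,7-dimethylcyclohepta-2,4-diene-1,6-diol (1β-OH, 9α-OH) | C[C@H]1[C@@H](O)C(C)=CC=C[C@@H]1O
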